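## Analysis of the target

The target 35 is a trans-fused hydrindan-2-one. Hydrindane numbers are used for it and for every intermediate: C1 (acyloxy methine), C2 (ketone), C3 (methine with the 1-hydroxyethyl group, carbinol carbon C1′), C3a and C7a (ring fusion), C4 (isopropyl methine), C5 (methylene), C6 (acyloxy methine), C7 (carbon of the exocyclic methylidene); β is the face of H-3a. There are eight stereocentres (C1, C3, C3a, C4, C6, C7a, C1′ and the α-carbon of the (R)-2-methylbutanoate) and one E-trisubstituted enoate. H-7a is α, so the fusion is trans-diaxial; the isopropyl group is β and equatorial, trans to C3; the C6 ester is α and axial; the C3 side chain is β, trans to C4, with an (S)-carbinol in a syn-aldol relation to C3a; the C1 ester is β, cis to C7 and close to the methylidene group. The sensitive groups are the α-acyloxy ketone (C1 is enolisable and its β configuration is expected to be the less stable one), the β-hydroxy ketone C2/C3/C1′ (retro-aldol, dehydration, epimerisation at C3) and the secondary allylic ester at C6 beside a 1,1-disubstituted alkene (ionisation, allylic transposition, double-bond migration). The synthesis is hard because six contiguous ring stereocentres must be set, because the oxygens at C1, C6 and C1′ end as two different esters and one free hydroxyl, and because C1 must be set late and without enolisation. The strategy rests on C5, the only unsubstituted ring carbon. It lies between oxygenated C6 and C4 with its branched three-carbon group, so a C6 ketone with an ester on C5 can act as a radical donor at C5 and a 2-methylpropenyl group on C3a as the acceptor, forming C4–C5 across two appendages that are already trans on the cyclopentane.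

## Retrosynthetic reasoning

35 from 34. The O–Si bond at C1′ is cut last. The group on that oxygen must come off beside two esters, an α-acyloxy ketone and an aldol, and it must outlast the acid that unmasks C1 and C2. Both demands point to the tert-butyldiphenylsilyl ether of 34, cleaved by buffered fluoride.

34 from 32 and 33. The C1–O bond is cut on the carbon side. Enolate oxidation next to the β substituent on C7a can only deliver the α oxygen, which is also the configuration that should survive enolisation. The β ester is therefore made from the α alcohol 32 and acid 33 by substitution with inversion, which the C2 carbonyl accelerates. Ester and configuration then arrive together, after the last step that could enolise C2. The forward reaction must substitute at a hindered secondary carbon without elimination toward C7a.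

32 from 30 (through 31), then 29, 27 with 28, and 26. The methylidene group is traced to a dimethylaminomethyl group on C7, from which amine oxide 31 can only remove H-7. C7 therefore stays tetrahedral while C6 is reduced, and a bulky hydride can attack the ketone of 26 from the equatorial side to give the axial alcohol 27. On a 2-methylidene ketone such reagents would add in the conjugate sense. The C6 ester (29) is put on before the acid step to 30, so that acid meets neither an allylic ester nor an exocyclic alkene and frees only the C1 hydroxyl.

26 from 24 (through 25) and 22. The carbon on C7 comes through the dianion of β-keto ester 22. The C6 ketone has two α-methylenes, and the ester that the key step leaves on C5 decides between them, since the second deprotonation can only occur at C7. A benzyl ester lets one hydrogenation saturate the isopropenyl group and release keto acid 25, which loses CO2 under neutral conditions that a β-amino ketone tolerates.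

22 from 19 (key disconnection). C4–C5 is cut because C5 can be made a stabilised, electrophilic radical between ketone and ester, and C4 is the inner carbon of an electron-rich alkene whose outer carbon becomes the isopropyl carbon. A cut at the ring fusion or at C6–C7 would force the ring-forming step to create the trans fusion itself. Here the fusion stereocentres are set beforehand on a cyclopentane, and the step gives the ring, the C4 stereocentre and the C6 carbonyl. The forward reaction must close 6-exo and not 7-endo, place the new C4 substituent equatorial, and end by oxidation of the adduct radical to an alkene.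

19 from 17 and 18, 17 from 16, 16 from 15. The β-keto ester is made by C-acylation of methyl ketone 17 with carbonate 18, and the methyl ketone from the allyl group of 16 by Wacker oxidation, which spares the trisubstituted alkene. C2 is masked as a dioxolane (16 from 15) because a free C2 ketone would let the side-chain enolates cyclise onto it and would allow β-elimination of the C1′ silyloxy group.

15 from 14, 14 from 12 (through 13). The C1 oxygen is introduced by hydroxylation of the kinetic enolate 13. Deprotonation goes to the C1 methylene and not to the C3 methine, and the oxidant arrives anti to both β neighbours. The oxygen is not placed on the enone before the conjugate additions, because an α-oxygenated enone can tautomerise through a symmetric 1,2-dicarbonyl form in which the ring stereocentre is lost.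

12 from 11, 11 from 7 and 8 (through 9 and 10). C3–C1′ is an aldol bond. The enolate is the one stored in silyl enol ether 7, so its regiochemistry is not in question. The syn relation of carbinol and C3a is the opposite of what the lithium enolate of a cyclic ketone gives, so a zirconium enolate (10) is used.

7 from 5 and 6, 5 from 1 and 2 (through 3 and 4). Two conjugate additions set C7a and C3a. The allyl group, the latent C7–C6–C5 chain, is added to 1 with loss of the silyloxy group, which transfers the chirality of 1 to the γ-carbon of enone 5. The 2-methylpropenyl group then adds anti to it. The reverse order would put the 2-methylpropenyl group on the γ-carbon of an enone, where a doubly allylic hydrogen invites conjugation and loss of the stereocentre.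

## Alternatives that were turned down

Alternative 1: The cut is at C1–C7a, with a temporary C2–C3a bond.
- Forward step: irradiation of enone A2 with ketene acetal A3 would give the trans-fused cyclobutane A1; acetal hydrolysis and a one-carbon ring expansion would then insert C3.
- For it: the strained trans fusion comes directly from the photoreaction, C4 is already present in A2, the acetal carbon reliably ends on C3a, and the bicycle is reached in very few steps. On speed to the bare skeleton it is stronger than the chosen route.
- Against it: the trans-fused bicyclo[4.2.0]octanone epimerises at C7a on any enolisation of the C7 ketone, and facial control by the C4 isopropyl group is modest. The ring expansion must insert a carbon that already carries the hydroxyethyl group, selectively on the C3a side. The oxygens at C1 and C6 would still have to be introduced on the bicycle without inherent control.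
- Comparison: the chosen route places the C1, C3 and C1′ substituents on a monocyclic cyclopentanone, where 1,2-induction is dependable, closes an unstrained ring across preset centres, and leaves the carbonyl at C6 where oxygen is needed.

Alternative 2: The cut is at C1–C2, with reversed polarity at C1.
- Forward step: stannane A5 would couple with its own thiol ester under zerovalent palladium with a copper carboxylate as thiolate scavenger, closing the cyclopentanone A4.
- For it: the C1 stereocentre is carried as a configurationally stable α-acyloxystannane, transferred with retention and already bearing the final ester. No late inversion and no protection of C1 are needed, which is better than the chosen route on that point.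
- Against it: ring closure with a secondary α-oxygenated stannane and an α-branched thiol ester has no close analogy, and transmetallation of secondary alkylstannanes is slow. A5 needs a stereodefined stannyl carbinol on a fully substituted cyclohexane, so C3a, C4, C7a and the methylidene group must all be built first without help from the key step. C6 is unoxidised in A4, so a late allylic oxidation beside an α-acyloxy ketone remains.
- Comparison: the chosen route pays with an inversion at C1, but its key step delivers the ring, C4 and the C6 oxygen.

Alternative 3: The cuts are at C3a–C7a and C6–C7.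
- Forward step: triene A7 would undergo an intramolecular Diels–Alder reaction, thermally or with a Lewis acid, to give hydrindene A6.
- For it: two bonds, both rings and up to four stereocentres form in one step, and the ester on C7 is the latent methylidene carbon. In bonds per step it is stronger than the chosen route.
- Against it: trienes of this tether length give cis- and trans-fused hydrindenes with little intrinsic bias. Facial control would depend on the single stereocentre C3 beside a ketal. The silyloxy diene would not tolerate the Lewis acid that trans selectivity would need. C4 is not set, because the C4–C5 alkene must later be hydrogenated from the correct face, and C1 carries no oxygen.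
- Comparison: the chosen route forms one bond in its key step, but the fusion is fixed beforehand, C4 is set in the ring closure, and the C1 oxygen is already in place.

Key step: step 10

Remark: 2, 6, 28 and 33 are taken as commercial; substituent positions of all intermediates are named by the hydrindane numbers of the atoms they become.

## Route

Step 1
Reactants: 1 (S)-4-(tert-butyldimethylsilyloxy)cyclopent-2-enone; 2 allylmagnesium bromide
Product: 5 (S)-4-allylcyclopent-2-enone, via silyl enol ether 3 (not isolated), via trans-3-allyl-4-silyloxycyclopentanone 4 (not isolated)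
Conditions: 2, CuBr·SMe2 (1.2 equiv), TMSCl, THF, −78 °C; 1 M HCl, THF, 0 °C; then DBU, CH2Cl2, 0 °C
Reagents that add atoms: none
Why: Allylcopper formed from 2 and CuBr·SMe2 adds in the 1,4 sense under TMSCl activation, anti to the silyloxy group, which sets the future C7a; hydrolysis of 3 and E1cB loss of silanolate from 4 transpose the enone, so the chirality of 1 is handed on to 5 (conjugate addition–elimination).

Step 2
Reactants: 5 (S)-4-allylcyclopent-2-enone; 6 2-methylprop-1-enylmagnesium bromide
Product: 7 3,4-trans-4-allyl-3-(2-methylprop-1-enyl)-1-(trimethylsilyloxy)cyclopent-1-ene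
Conditions: 6, CuBr·SMe2 (10 mol %), TMSCl, THF, −78 °C; Et3N, pentane
Reagents that add atoms: chlorotrimethylsilane, C[Si](C)(C)Cl
Why: Copper-catalysed conjugate addition of the alkenyl Grignard reagent occurs anti to the allyl group on the neighbouring carbon, which sets C3a trans to C7a, and the enolate is stored regiospecifically as the silyl enol ether toward C3.

Step 3
Reactants: 7 silyl enol ether; 8 acetaldehyde
Product: 11 2,3-trans-3,4-trans-4-allyl-2-[(1S)-1-hydroxyethyl]-3-(2-methylprop-1-enyl)cyclopentanone, via lithium enolate 9 (not isolated), via zirconium enolate 10 (not isolated)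
Conditions: MeLi, THF, 0 °C; Cp2ZrCl2, −78 → −30 °C; 8, −78 °C; H2O
Reagents that add atoms: none
Why: MeLi releases enolate 9 without equilibration and Cp2ZrCl2 turns it into zirconium enolate 10, a class of enolate that gives syn aldols whatever the enolate geometry; the aldehyde approaches C3 on the β face, anti to the 2-methylpropenyl group on C3a, so C3 and the (S)-carbinol C1′ are set together (directed aldol addition).

Step 4
Reactants: 11 syn aldol
Product: 12 tert-butyldiphenylsilyl ether of 11
Conditions: TBDPSCl, imidazole, DMAP (cat.), DMF, 40 °C
Reagents that add atoms: tert-butyl(chloro)diphenylsilane, CC(C)(C)[Si](Cl)(c1ccccc1)c1ccccc1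
Why: Silylation of the secondary alcohol blocks retro-aldol and elimination in the basic steps that follow; this acid-resistant group is meant to survive step 15 and to be removed last.

Step 5
Reactants: 12 silylated aldol
Product: 14 C1 α-hydroxy ketone (5-hydroxy derivative of 12, hydroxyl trans to the allyl group), via lithium enolate 13 (not isolated)
Conditions: LiN(i-Pr)2, THF, −78 °C; 2-(phenylsulfonyl)-3-phenyloxaziridine, −78 °C; H2O
Reagents that add atoms: 2-(phenylsulfonyl)-3-phenyloxaziridine, O=S(=O)(c1ccccc1)N1OC1c1ccccc1
Why: The amide base removes a proton from the less hindered C1 methylene in preference to the C3 methine, and the oxaziridine transfers oxygen to enolate 13 on the α face, anti to the allyl group on C7a and to the side chain on C3 (electrophilic enolate hydroxylation); the α alcohol is the epimer that withstands later enolisation and is inverted only in step 17.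

Step 6
Reactants: 14 α-hydroxy ketone
Product: 15 tert-butyldimethylsilyl ether of 14
Conditions: TBSOTf, 2,6-lutidine, CH2Cl2, −78 °C
Reagents that add atoms: tert-butyldimethylsilyl trifluoromethanesulfonate, CC(C)(C)[Si](C)(C)OS(=O)(=O)C(F)(F)F
Why: Silyl triflate with a hindered base silylates the α-hydroxy ketone at low temperature without ketol isomerisation; this is the more acid-labile of the two silyl ethers, as step 15 requires.

Step 7
Reactants: 15 bis-silylated ketone
Product: 16 ethylene ketal of 15 (dioxolane at C2)
Conditions: (TMSOCH2)2, TMSOTf (5 mol %), CH2Cl2, −78 → −20 °C; pyridine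
Reagents that add atoms: 1,2-bis(trimethylsilyloxy)ethane, C[Si](C)(C)OCCO[Si](C)(C)C
Why: Silyl-triflate-catalysed ketalisation with the bis-silyl ether of ethylene glycol proceeds at low temperature without enolising C1 or C3; the dioxolane keeps C2 out of the enolate chemistry of steps 9 and 11 and out of the reduction of step 13.

Step 8
Reactants: 16 allyl ketal
Product: 17 methyl ketone (2-oxopropyl group on C7a)
Conditions: PdCl2 (10 mol %), Cu(OAc)2 (20 mol %), O2 (1 atm), DMA/H2O 7:1, 25 °C
Reagents that add atoms: water, O
Why: Wacker oxidation with divalent palladium converts the terminal alkene into the methyl ketone with Markovnikov selectivity, while the trisubstituted alkene does not react; Cu(OAc)2 in place of a copper chloride keeps the medium mild enough for the ketal and the silyl ethers.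

Step 9
Reactants: 17 methyl ketone; 18 dibenzyl carbonate
Product: 19 benzyl β-keto ester (4-benzyloxy-2,4-dioxobutyl chain on C7a, 2-methylpropenyl group on C3a)
Conditions: NaH, 18, THF, 65 °C; AcOH
Reagents that add atoms: none
Why: Claisen-type C-acylation of the methyl ketone occurs at the methyl group, the less substituted α-position, and is driven by formation of the β-keto ester enolate; the benzyl ester is chosen for its hydrogenolytic removal in step 12.

Step 10
Reactants: 19 benzyl β-keto ester
Product: 22 trans-hydrindane C6 keto ester with 4β-isopropenyl and 5α-benzyloxycarbonyl groups, via C5 radical 20 (not isolated), via tertiary radical 21 (not isolated)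
Conditions: Mn(OAc)3·2H2O (2.1 equiv), Cu(OAc)2·H2O (1.0 equiv), degassed AcOH, 25 °C
Reagents that add atoms: none
Why: Trivalent manganese (Mn(OAc)3) forms the enolate of the β-keto ester and oxidises it by one electron to the electrophilic C5 radical 20, which adds to C4, the nearer carbon of the electron-rich alkene, closing the six-membered ring in the 6-exo-trig mode to give tertiary radical 21; divalent copper (Cu(OAc)2) captures 21 and β-hydride loss from a methyl group gives the isopropenyl group, the univalent copper being reoxidised by trivalent manganese. The closest known reaction type is the oxidative free-radical cyclisation of unsaturated β-keto esters with Mn(OAc)3 and Cu(OAc)2, including 6-exo closures that end in an isopropenyl group. The ring closes across the C3a and C7a appendages, which are already trans, so only the trans-hydrindane can form, with both bonds to the cyclopentane equatorial in a chair transition state. C4 is controlled by allylic 1,3-strain: H-3a eclipses the alkene so that the cis methyl group avoids C3, the radical arrives from the C7a side, and the former alkene terminus ends up equatorial (β) with H-4 anti to H-3a. C5 is not set kinetically; it is enolisable, should settle with the ester equatorial (α), and is removed in step 12. The step needs 6-exo over 7-endo closure, which polarity matching and formation of the tertiary radical secure, and oxidation of 21 in preference to hydrogen abstraction, which the stoichiometric Cu(OAc)2 secures. The ketal, the silyl ethers and the benzyl ester offer no site that the radical or the oxidant attacks at 25 °C.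

Step 11
Reactants: 22 cyclised keto ester
Product: 24 C7 dimethylaminomethyl derivative of 22, via dilithium dienolate 23 (not isolated)
Conditions: LiN(i-Pr)2 (2.3 equiv), THF, −78 → 0 °C; CH2=NMe2+ I−, −78 → 0 °C; AcOH
Reagents that add atoms: dimethylmethylideneammonium iodide, C[N+](C)=C.[I-]
Why: Two equivalents of amide base give dienolate 23, whose more basic terminus C7 attacks the iminium ion (Mannich alkylation of a β-keto ester dianion), so the C5 ester directs the one-carbon unit to C7; the configurations at C5 and C7 (C7 drawn as the product of axial attack) do not matter, since both are removed or equilibrated in step 12.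

Step 12
Reactants: 24 Mannich base
Product: 26 7α-(dimethylaminomethyl)-4β-isopropyl C6 ketone, via amino keto acid 25 (not isolated)
Conditions: H2 (1 atm), 10% Pd/C, EtOAc, 25 °C; filter; toluene, 60 °C; then Et3N, MeOH, 25 °C
Reagents that add atoms: none
Why: Hydrogenation saturates the 1,1-disubstituted alkene without touching C4 and cleaves the benzyl ester; keto acid 25 loses CO2 on gentle warming, and the amine base lets the C7 substituent settle in the equatorial (α) position beside the ketone.

Step 13
Reactants: 26 amino ketone
Product: 27 6α (axial) alcohol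
Conditions: LiBH(s-Bu)3, THF, −78 °C; H2O
Reagents that add atoms: none
Why: The bulky borohydride approaches the cyclohexanone from the equatorial side, away from the axial hydrogens on C4 and C7a, and gives the axial alcohol cis to the equatorial C7 substituent; the ketal shields C2.

Step 14
Reactants: 27 amino alcohol; 28 (E)-3-methylpent-2-enoic acid
Product: 29 C6 (E)-3-methylpent-2-enoate of 27
Conditions: 28, DCC, DMAP, CH2Cl2, 25 °C
Reagents that add atoms: none
Why: Carbodiimide esterification with DMAP (Steglich esterification) acylates the axial alcohol under neutral conditions that leave the E geometry of the enoate unchanged.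

Step 15
Reactants: 29 amino ester
Product: 30 C2 ketone with free 1α-hydroxyl (silyl ether on C1′ retained)
Conditions: aq. HCl (2 M), THF, 40 °C
Reagents that add atoms: water, O
Why: Aqueous acid hydrolyses the dioxolane and the tert-butyldimethylsilyl ether, whereas the tert-butyldiphenylsilyl ether, the enoate and the protonated amine should persist; C1 and C3 are both in their more stable configurations, so enolisation of the freed ketone does no harm.

Step 16
Reactants: 30 amino ketol
Product: 32 C7 methylidene ketol, via amine oxide 31 (not isolated)
Conditions: mCPBA (1.05 equiv), CH2Cl2, 0 °C; basic Al2O3; then DMSO/THF, 60 °C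
Reagents that add atoms: none
Why: The peracid oxidises only the tertiary amine, and amine oxide 31 undergoes Cope elimination through a five-membered syn transition state in which H-7 is the only β-hydrogen, so the exocyclic alkene forms without acid or base and cannot end up in the ring.

Step 17
Reactants: 32 α-hydroxy ketone; 33 (R)-2-methylbutanoic acid
Product: 34 C1 β-(R)-2-methylbutanoate (silyl ether on C1′)
Conditions: 33, PPh3, DIAD, toluene, 0 → 25 °C
Reagents that add atoms: none
Why: In the Mitsunobu reaction the α-hydroxyl becomes an oxyphosphonium leaving group and is displaced by the carboxylate of 33 in an SN2 step that the adjacent carbonyl accelerates; inversion puts the ester on the β face of C1, and the stereocentre of the acid is not involved.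

Step 18
Reactants: 34 silyl ether
Product: 35 target
Conditions: HF·pyridine, pyridine/THF, 0 → 25 °C
Reagents that add atoms: none
Why: Buffered HF·pyridine cleaves the remaining silyl ether under weakly acidic conditions, which avoid acyl migration, epimerisation at C1 and retro-aldol or dehydration of the β-hydroxy ketone.

## Compound list

1 | (S)-4-(tert-butyldimethylsilyloxy)cyclopent-2-enone | O=C1C=C[C@@H](O[Si](C)(C)C(C)(C)C)C1 | starting material
2 | allylmagnesium bromide | C=CC[Mg]Br | starting material
3 | 3,4-trans-3-allyl-4-(tert-butyldimethylsilyloxy)-1-(trimethylsilyloxy)cyclopent-1-ene | C[Si](C)(C)OC1=C[C@H](CC=C)[C@@H](O[Si](C)(C)C(C)(C)C)C1 | intermediate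
4 | 3,4-trans-3-allyl-4-(tert-butyldimethylsilyloxy)cyclopentanone | O=C1C[C@H](CC=C)[C@@H](O[Si](C)(C)C(C)(C)C)C1 | intermediate
5 | (S)-4-allylcyclopent-2-enone | O=C1C[C@H](CC=C)C=C1 | intermediate
6 | 2-methylprop-1-enylmagnesium bromide | CC(C)=C[Mg]Br | starting material
7 | 3,4-trans-4-allyl-3-(2-methylprop-1-enyl)-1-(trimethylsilyloxy)cyclopent-1-ene | C=CC[C@@H]1[C@H](C=C(O[Si](C)(C)C)C1)C=C(C)C | intermediate
8 | acetaldehyde | CC=O | starting material
9 | lithium 3,4-trans-4-allyl-3-(2-methylprop-1-enyl)cyclopent-1-en-1-olate | C=CC[C@@H]1[C@H](C=C(O[Li])C1)C=C(C)C | intermediate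
10 | chlorobis(cyclopentadienyl)zirconium enolate corresponding to 9 (cyclopentadienyl rings written as σ-bonded) | C=CC[C@@H]1[C@H](C=C(O[Zr](Cl)(C2C=CC=C2)C2C=CC=C2)C1)C=C(C)C | intermediate
11 | 2,3-trans-3,4-trans-4-allyl-2-[(1S)-1-hydroxyethyl]-3-(2-methylprop-1-enyl)cyclopentanone (syn aldol) | C=CC[C@@H]1[C@H]([C@H]([C@H](C)O)C(=O)C1)C=C(C)C | intermediate
12 | 2,3-trans-3,4-trans-4-allyl-2-[(1S)-1-(tert-butyldiphenylsilyloxy)ethyl]-3-(2-methylprop-1-enyl)cyclopentanone | C=CC[C@@H]1[C@H]([C@H]([C@H](C)O[Si](c2ccccc2)(c2ccccc2)C(C)(C)C)C(=O)C1)C=C(C)C | intermediate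
13 | lithium enolate of 12 toward C5 of the cyclopentanone (C1 in hydrindane numbering) | C=CC[C@@H]1[C@H]([C@H]([C@H](C)O[Si](c2ccccc2)(c2ccccc2)C(C)(C)C)C(O[Li])=C1)C=C(C)C | intermediate
14 | all-trans 4-allyl-5-hydroxy-2-[(1S)-1-(tert-butyldiphenylsilyloxy)ethyl]-3-(2-methylprop-1-enyl)cyclopentanone | C=CC[C@@H]1[C@H]([C@H]([C@H](C)O[Si](c2ccccc2)(c2ccccc2)C(C)(C)C)C(=O)[C@H]1O)C=C(C)C | intermediate
15 | all-trans 4-allyl-5-(tert-butyldimethylsilyloxy)-2-[(1S)-1-(tert-butyldiphenylsilyloxy)ethyl]-3-(2-methylprop-1-enyl)cyclopentanone | C=CC[C@@H]1[C@H]([C@H]([C@H](C)O[Si](c2ccccc2)(c2ccccc2)C(C)(C)C)C(=O)[C@H]1O[Si](C)(C)C(C)(C)C)C=C(C)C | intermediate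
16 | ethylene ketal of 15 | C=CC[C@@H]1[C@H]([C@H]([C@H](C)O[Si](c2ccccc2)(c2ccccc2)C(C)(C)C)C2(OCCO2)[C@H]1O[Si](C)(C)C(C)(C)C)C=C(C)C | intermediate
17 | methyl ketone: 16 with a 2-oxopropyl group in place of the allyl group | CC(=O)C[C@@H]1[C@H]([C@H]([C@H](C)O[Si](c2ccccc2)(c2ccccc2)C(C)(C)C)C2(OCCO2)[C@H]1O[Si](C)(C)C(C)(C)C)C=C(C)C | intermediate
18 | dibenzyl carbonate | O=C(OCc1ccccc1)OCc1ccccc1 | starting material
19 | benzyl 3-oxo-4-(cyclopentyl)butanoate: β-keto ester chain on C7a, 2-methylpropenyl group on C3a, 1α-silyloxy, C2 ketal, 3β-[(1S)-1-silyloxyethyl] | O=C(CC(=O)C[C@@H]1[C@H]([C@H]([C@H](C)O[Si](c2ccccc2)(c2ccccc2)C(C)(C)C)C2(OCCO2)[C@H]1O[Si](C)(C)C(C)(C)C)C=C(C)C)OCc1ccccc1 | intermediate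
20 | C5 radical of 19 (radical between ketone and ester) | O=C([CH]C(=O)C[C@@H]1[C@H]([C@H]([C@H](C)O[Si](c2ccccc2)(c2ccccc2)C(C)(C)C)C2(OCCO2)[C@H]1O[Si](C)(C)C(C)(C)C)C=C(C)C)OCc1ccccc1 | intermediate
21 | cyclised tertiary radical (2-propyl radical on C4 of the trans-hydrindane) | C1[C@@H]2[C@H]([C@H]([C@H](C)O[Si](c4ccccc4)(c4ccccc4)C(C)(C)C)C3(OCCO3)[C@H]2O[Si](C)(C)C(C)(C)C)[C@@H]([C](C)C)[C@H](C(=O)OCc3ccccc3)C1=O | intermediate
22 | benzyl 1α-(tert-butyldimethylsilyloxy)-3β-[(1S)-1-(tert-butyldiphenylsilyloxy)ethyl]-2,2-(ethylenedioxy)-6-oxo-4β-(prop-1-en-2-yl)-trans-hydrindane-5α-carboxylate (H-3a β, H-7a α) | C1[C@@H]2[C@H]([C@H]([C@H](C)O[Si](c4ccccc4)(c4ccccc4)C(C)(C)C)C3(OCCO3)[C@H]2O[Si](C)(C)C(C)(C)C)[C@@H](C(C)=C)[C@H](C(=O)OCc3ccccc3)C1=O | intermediate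
23 | dilithium dienolate of 22 (C7=C6–O and C5=C(O)OBn) | C=1[C@@H]2[C@H]([C@H]([C@H](C)O[Si](c4ccccc4)(c4ccccc4)C(C)(C)C)C3(OCCO3)[C@H]2O[Si](C)(C)C(C)(C)C)[C@@H](C(C)=C)C(=C(O[Li])OCc3ccccc3)C=1O[Li] | intermediate
24 | 7β-(dimethylaminomethyl) derivative of 22 | CN(C)C[C@H]1[C@@H]2[C@H]([C@H]([C@H](C)O[Si](c4ccccc4)(c4ccccc4)C(C)(C)C)C3(OCCO3)[C@H]2O[Si](C)(C)C(C)(C)C)[C@@H](C(C)=C)[C@H](C(=O)OCc3ccccc3)C1=O | intermediate
25 | 7β-(dimethylaminomethyl)-4β-isopropyl-6-oxo acid (24 after hydrogenation and loss of the benzyl group) | CN(C)C[C@H]1[C@@H]2[C@H]([C@H]([C@H](C)O[Si](c4ccccc4)(c4ccccc4)C(C)(C)C)C3(OCCO3)[C@H]2O[Si](C)(C)C(C)(C)C)[C@@H](C(C)C)[C@H](C(=O)O)C1=O | intermediate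
26 | 7α-(dimethylaminomethyl)-4β-isopropyl-1α-(tert-butyldimethylsilyloxy)-3β-[(1S)-1-(tert-butyldiphenylsilyloxy)ethyl]-2,2-(ethylenedioxy)-trans-hydrindan-6-one | CN(C)C[C@@H]1[C@@H]2[C@H]([C@H]([C@H](C)O[Si](c4ccccc4)(c4ccccc4)C(C)(C)C)C3(OCCO3)[C@H]2O[Si](C)(C)C(C)(C)C)[C@@H](C(C)C)CC1=O | intermediate
27 | 6α-alcohol from 26 (axial hydroxyl) | CN(C)C[C@@H]1[C@@H]2[C@H]([C@H]([C@H](C)O[Si](c4ccccc4)(c4ccccc4)C(C)(C)C)C3(OCCO3)[C@H]2O[Si](C)(C)C(C)(C)C)[C@@H](C(C)C)C[C@@H]1O | intermediate
28 | (E)-3-methylpent-2-enoic acid | CC/C(C)=C/C(=O)O | starting material
29 | 6α-[(E)-3-methylpent-2-enoate] of 27 | CN(C)C[C@@H]1[C@@H]2[C@H]([C@H]([C@H](C)O[Si](c4ccccc4)(c4ccccc4)C(C)(C)C)C3(OCCO3)[C@H]2O[Si](C)(C)C(C)(C)C)[C@@H](C(C)C)C[C@@H]1OC(=O)/C=C(\C)CC | intermediate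
30 | 29 with free C2 ketone and free 1α-hydroxyl | CN(C)C[C@@H]1[C@@H]2[C@H]([C@H]([C@H](C)O[Si](c3ccccc3)(c3ccccc3)C(C)(C)C)C(=O)[C@H]2O)[C@@H](C(C)C)C[C@@H]1OC(=O)/C=C(\C)CC | intermediate
31 | N-oxide of 30 | C[N+](C)([O-])C[C@@H]1[C@@H]2[C@H]([C@H]([C@H](C)O[Si](c3ccccc3)(c3ccccc3)C(C)(C)C)C(=O)[C@H]2O)[C@@H](C(C)C)C[C@@H]1OC(=O)/C=C(\C)CC | intermediate
32 | 1α-hydroxy-7-methylidene-4β-isopropyl-6α-[(E)-3-methylpent-2-enoyloxy]-3β-[(1S)-1-(tert-butyldiphenylsilyloxy)ethyl]-trans-hydrindan-2-one | C=C1[C@@H]2[C@H]([C@H]([C@H](C)O[Si](c3ccccc3)(c3ccccc3)C(C)(C)C)C(=O)[C@H]2O)[C@@H](C(C)C)C[C@@H]1OC(=O)/C=C(\C)CC | intermediate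
33 | (R)-2-methylbutanoic acid | CC[C@@H](C)C(=O)O | starting material
34 | 1β-[(R)-2-methylbutanoyloxy] analogue of 32 (C1 inverted, silyl ether on C1′) | C=C1[C@@H]2[C@H]([C@H]([C@H](C)O[Si](c3ccccc3)(c3ccccc3)C(C)(C)C)C(=O)[C@@H]2OC(=O)[C@H](C)CC)[C@@H](C(C)C)C[C@@H]1OC(=O)/C=C(\C)CC | intermediate
35 | CNP0224363.1 | C=C1[C@@H]2[C@H]([C@H]([C@H](C)O)C(=O)[C@@H]2OC(=O)[C@H](C)CC)[C@@H](C(C)C)C[C@@H]1OC(=O)/C=C(\C)CC | target

## Step count and least certain steps

Total: 18 steps. Longest linear sequence: 18 steps, from 1 to 35.

Step 10 (key step). The most likely failure is a second oxidation: 22 is again a β-keto ester with a hydrogen on C5, it enolises readily, and trivalent manganese can oxidise it further (dehydrogenation across C4–C5 or acetoxylation at C5). Slow loss of the dioxolane in wet AcOH is a lesser concern. Fallback: block C5 before the cyclisation. Starting from 19, N-chlorosuccinimide with Mg(ClO4)2 would give the α-chloro keto ester F1. The same Mn(OAc)3/Cu(OAc)2 cyclisation would give the chloro ester F2, which has no hydrogen on C5 and cannot be oxidised again. Zn in AcOH would then remove the chlorine and return to 22.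

Step 17. Substitution may be slow, because the carboxylate must enter on the β face of C1 beside the methylidene group and 33 is a weak, α-branched acid. Elimination toward C7a, or esterification with retention through an acyloxyphosphonium species, could then take over. Fallback: separate activation from displacement. From 32, MsCl and Et3N would give the α-keto mesylate F3, and caesium (R)-2-methylbutanoate (from 33 and Cs2CO3) in DMF would displace it with inversion to give 34.

Step 15. The dioxolane is flanked by two substituted carbons and deactivated by the α-oxygen. Its hydrolysis may lag behind loss of the tert-butyldiphenylsilyl group or behind β-elimination of the silyloxy group from the freed ketone. Fallback: unmask in two stages. From 29, camphorsulfonic acid in MeOH would remove only the tert-butyldimethylsilyl group and give the hydroxy ketal F4. With the neighbouring silyl group gone, the ketal would be exchanged onto acetone (TsOH·H2O in excess over the amine, acetone, 40 °C) to reach 30.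

Step 3. The syn selectivity of the zirconium enolate toward a small, enolisable aldehyde may be insufficient, or incomplete transmetallation may let the lithium enolate give the anti aldol. Fallback: a metal-free enolate. From 7, a catalytic amount of tris(dimethylamino)sulfonium difluorotrimethylsilicate with 8 would generate the naked enolate, which reacts through an open transition state to give the syn aldol as its trimethylsilyl ether F5. Dilute acid would then give 11.

Step 7. Ketal formation at a cyclopentanone substituted on both α-carbons may stall for steric reasons. Fallback: ketalise before the bulky silyl group is on C1. From 14, the same reagents would give the trimethylsilyl-protected ketal F6. K2CO3 in MeOH would free the hydroxy ketal F7, and TBSOTf with 2,6-lutidine would give 16.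

## Further compounds

F1 | step 10 | α-chloro derivative of 19 (chlorine on C5, both epimers) | O=C(C(Cl)C(=O)C[C@@H]1[C@H]([C@H]([C@H](C)O[Si](c2ccccc2)(c2ccccc2)C(C)(C)C)C2(OCCO2)[C@H]1O[Si](C)(C)C(C)(C)C)C=C(C)C)OCc1ccccc1
F2 | step 10 | 5-chloro derivative of 22 (configuration at C5 not defined) | C1[C@@H]2[C@H]([C@H]([C@H](C)O[Si](c4ccccc4)(c4ccccc4)C(C)(C)C)C3(OCCO3)[C@H]2O[Si](C)(C)C(C)(C)C)[C@@H](C(C)=C)C(Cl)(C(=O)OCc3ccccc3)C1=O
F3 | step 17 | 1α-methanesulfonate of 32 | C=C1[C@@H]2[C@H]([C@H]([C@H](C)O[Si](c3ccccc3)(c3ccccc3)C(C)(C)C)C(=O)[C@H]2OS(C)(=O)=O)[C@@H](C(C)C)C[C@@H]1OC(=O)/C=C(\C)CC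
F4 | step 15 | 29 without the tert-butyldimethylsilyl group (1α-hydroxy ketal) | CN(C)C[C@@H]1[C@@H]2[C@H]([C@H]([C@H](C)O[Si](c4ccccc4)(c4ccccc4)C(C)(C)C)C3(OCCO3)[C@H]2O)[C@@H](C(C)C)C[C@@H]1OC(=O)/C=C(\C)CC
F5 | step 3 | trimethylsilyl ether of 11 | C=CC[C@@H]1[C@H]([C@H]([C@H](C)O[Si](C)(C)C)C(=O)C1)C=C(C)C
F6 | step 7 | ethylene ketal of 14 with a trimethylsilyl ether on C1 | C=CC[C@@H]1[C@H]([C@H]([C@H](C)O[Si](c2ccccc2)(c2ccccc2)C(C)(C)C)C2(OCCO2)[C@H]1O[Si](C)(C)C)C=C(C)C
F7 | step 7 | ethylene ketal of 14 (free 1α-hydroxyl) | C=CC[C@@H]1[C@H]([C@H]([C@H](C)O[Si](c2ccccc2)(c2ccccc2)C(C)(C)C)C2(OCCO2)[C@H]1O)C=C(C)C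
A1 | alternative 1 | trans-fused 7,7-diethoxy-5-isopropylbicyclo[4.2.0]octan-2-one | O=C1[C@@H]2[C@H](C(OCC)(OCC)C2)[C@@H](C(C)C)CC1
A2 | alternative 1 | (R)-4-isopropylcyclohex-2-enone | O=C1C=C[C@@H](C(C)C)CC1
A3 | alternative 1 | 1,1-diethoxyethene | C=C(OCC)OCC
A4 | alternative 2 | 1β-[(R)-2-methylbutanoyloxy]-3β-[(1S)-1-(tert-butyldimethylsilyloxy)ethyl]-4β-isopropyl-7-methylidene-trans-hydrindan-2-one | C=C1[C@@H]2[C@H]([C@H]([C@H](C)O[Si](C)(C)C(C)(C)C)C(=O)[C@@H]2OC(=O)[C@H](C)CC)[C@@H](C(C)C)CC1
A5 | alternative 2 | cyclohexane precursor with (acyloxy)(tributylstannyl)methyl group on C7a and S-phenyl thiol ester as C2 | C=C1[C@@H]([C@@H](OC(=O)[C@H](C)CC)[Sn](CCCC)(CCCC)CCCC)[C@H]([C@H]([C@H](C)O[Si](C)(C)C(C)(C)C)C(=O)Sc2ccccc2)[C@@H](C(C)C)CC1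
A6 | alternative 3 | methyl 2,2-(ethylenedioxy)-4-isopropyl-3β-[(1S)-1-(tert-butyldimethylsilyloxy)ethyl]-6α-(triethylsilyloxy)-trans-hydrind-4-ene-7α-carboxylate | COC(=O)[C@@H]1[C@@H]2[C@H]([C@H]([C@H](C)O[Si](C)(C)C(C)(C)C)C3(OCCO3)C2)C(C(C)C)=C[C@@H]1O[Si](CC)(CC)CC
A7 | alternative 3 | triene: (E)-enoate and (E,E)-1-(triethylsilyloxy)-3-isopropyl diene joined through the ketal carbon and C3 | COC(=O)/C=C/CC1(OCCO1)[C@@H]([C@H](C)O[Si](C)(C)C(C)(C)C)/C=C(C(C)C)/C=C/O[Si](CC)(CC)CC
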